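All runs are calculated for an exercise; noise was put on by code.

Each proposed step spends one partner and none gives one back, so the partner charged is a budget that can be paid out once.

the same everywhere: substrate 20 mM

| charge | partner | remark | time |
|---|---|---|---|
| maple | 11 mM | run made earlier |  |
| elm | 31 mM | run made earlier |  |
| larch | 73 mM | run made earlier |  |
| Monday's | 10.0 mM |  | 3.0 h |
| Sunday's | 16.0 mM |  | 3.0 h |
| Tuesday's | 80.0 mM |  | 3.0 h |

| run | time / h | single product / % | substrate / % |
|---|---|---|---|
| maple | 0.667 | 10.8 | 65.0 |
| maple | 1.33 | 11.6 | 61.4 |
| maple | 2.00 | 12.7 | 63.2 |
| maple | 2.50 | 11.8 | 62.6 |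
| maple | 3.00 | 11.4 | 63.9 |
| elm | 0.250 | 10.3 | 43.7 |
| elm | 0.417 | 8.4 | 32.4 |
| elm | 0.833 | 6.7 | 24.2 |
| elm | 1.50 | 5.5 | 18.0 |
| elm | 3.00 | 4.8 | 16.4 |
| larch | 0.667 | 0.1 | 1.3 |
| larch | 1.33 | 0 | 0 |
| larch | 2.00 | 0 | 0 |
| larch | 2.50 | 0.3 | 0 |
| larch | 3.00 | 0 | 0.7 |

(each reading ± 1 percentage point)

- steps that have been proposed: substrate + partner -> single product + released group; substrate + partner -> other mono adduct + released group; partner + single product -> bis adduct + released group; partner + other mono adduct -> bis adduct + released group; partner + single product -> over-reaction product

- single product at the end, in percent of the substrate charged, for each flask in turn (Monday's, Sunday's, Tuesday's)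

Watch the rate in the elm run. The substrate's loss per unit of substrate, the ln of the ratio of readings over each interval, starts at 3.31 /h. Between 0.833 h and 1.50 h it reads 0.444 /h, slower by a factor of 7.45. Dividing by [substrate] has already taken out the substrate's own fall, so I put this slowing down to [partner].

In the maple run, the substrate reads 65.0% at 0.667 h and 63.9% at 3.00 h, a gap about the size of the scatter. I therefore take partner as the limiting reagent there and count its 11 mM as paid for 7.22 mM of substrate lost. That gives 1.52: the partner cost, partner paid per substrate lost.

At that cost, my own reckoning leaves 67.2% of the substrate in Monday's flask. Monday's charge lies next to maple's, so I expect single product near maple's 11.4%. Tuesday's 80.0 mM is more than the 40.0 mM that two partners for each substrate would take, so I expect it to read like larch, 0%.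

The forecast gives 11.4%, 11.5% and 0.1% for Monday's, Sunday's and Tuesday's, holding that “the end state depends on stoichiometry rather than time”.

The flasks give 11.5%, 10.9% and <0.001%.

    substrate + partner → single product + released group (k = 1.91 /M/min)
    substrate + partner → other mono adduct + released group (k = 0.875 /M/min)
    partner + single product → bis adduct + released group (k = 4.47 /M/min)
    partner + other mono adduct → bis adduct + released group (k = 3.63 /M/min)
    partner + single product → over-reaction product (k = 5.59 /M/min)

The partner cost of 1.52 left 67.2% against 65.1% in Monday's flask, and 47.5% against 49.6% in Sunday's. The forecast would fail if the end moved with time, but Sunday's single product stands at 10.9% at 3.00 h and 10.9% at 30.0 h. In Monday's flask at 0.149 h, single product was made 1.84 times faster than it was used up, while its half-life by the over-reaction step was 0.36 h, short against 3.0 h. By 3.00 h, Monday's partner stands at 0% of its charge.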